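**Direct plan and its weak points**

A direct plan would hang a prochiral oxetane on ring B by a Negishi coupling and add the ring D propargyl ether, to give the aryl oxetane A1.
A chiral phosphoric acid would then let the symmetric phenol A2 open the oxetane to the alcohol A3 (C3 set), a Mitsunobu reaction would close ring C to the chroman A4, and a Claisen cascade at 150 °C on the chroman A4 would build ring D before ester cleavage.
- Weakest: the enantioselective Friedel–Crafts opening of the oxetane. It would set C3 with a carbon nucleophile that its formyl group deactivates, next to an acid-labile tertiary propargyl ether, and without precedent for this bond.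
- Weak: the run-up to A1. Silylation, zinc insertion, coupling and desilylation would be spent on a three-carbon handle that carries no stereochemistry.
- Weak: the thermal closure of ring D. It would come at the end, at 150 °C, on the free chelated hydroxy aldehyde, when the material is most valuable.

**Retrosynthetic overview of the new route**

The target is cut at C3–C1', the bond between the only stereocentre (C3 of ring C) and ring B: the chroman half (rings A and C) becomes the 2H-chromene 6, the chromene half (rings B and D) the aryl iodide 11.
Both pyran rings are closed from aryl propargyl ethers before the union: ring C by gold-catalysed hydroarylation on the formyl-blocked ring A, ring D by a Claisen cascade on ring B.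
The union is an enantioselective reductive Heck reaction that forms C3–C1' and sets C3 (R) in the same operation, at the most convergent point of the route.
No oxetane, no Mitsunobu closure and no late thermal step are needed: the formyl group is carried from the start and the last step is a mild ester methanolysis.

Key step: step 7

Remark on the chemistry: the sense of induction of the ligand in step 7 cannot be predicted with certainty. The form of Xyl-SDP(O) (7-[bis(3,5-dimethylphenyl)phosphino]-7'-[bis(3,5-dimethylphenyl)phosphoryl]-1,1'-spirobiindane) that gives the drawn configuration would be chosen by a test on the parent 2H-chromene.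

**Route**

Step 1
Reactants: 1 2,4,6-trihydroxybenzaldehyde
Product: 2 2,6-dihydroxy-4-methoxybenzaldehyde
Conditions: Me2SO4 (1.0 equiv), K2CO3 (1.0 equiv), acetone, 0 → 25 °C
Reagents that add atoms: dimethyl sulfate, COS(=O)(=O)OC
Why: Williamson O-methylation with one equivalent of a hard electrophile should go to the 4-OH, the only hydroxyl not hydrogen-bonded to the formyl group and the most acidic one, leaving a symmetric phenol in which the formyl group blocks the carbon between the two remaining OH groups.

Step 2
Reactants: 2 2,6-dihydroxy-4-methoxybenzaldehyde; 3 3-bromoprop-1-yne (propargyl bromide)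
Product: 4 2-hydroxy-4-methoxy-6-(prop-2-yn-1-yloxy)benzaldehyde
Conditions: 3 (1.05 equiv), K2CO3 (1.1 equiv), DMF, 0 → 25 °C
Reagents that add atoms: none
Why: Williamson mono-O-propargylation of one of the two equivalent OH groups should be self-limiting, because the remaining OH becomes the sole hydrogen-bond donor to the formyl group and is less acidic; it places the three carbons of ring C on the future O1.

Step 3
Reactants: 4 2-hydroxy-4-methoxy-6-(prop-2-yn-1-yloxy)benzaldehyde
Product: 6 8-formyl-5-methoxy-2H-chromen-7-yl pivalate, via free hydroxy chromene 5 (not isolated)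
Conditions: Ph3PAuNTf2 (2 mol%), dry CH2Cl2, 25 → 40 °C; then Et3N (2.0 equiv), DMAP (5 mol%), PivCl (1.3 equiv), 0 → 25 °C
Reagents that add atoms: pivaloyl chloride, CC(C)(C)C(Cl)=O
Why: Gold-catalysed 6-endo intramolecular hydroarylation of the aryl propargyl ether (a known route to 2H-chromenes) at the only free ortho carbon, which is activated by the ortho OMe and the para OH, should close ring C, and the phenol is then acylated in the same flask so that no acidic OH enters the palladium step.

Step 4
Reactants: 7 4-iodobenzene-1,3-diol (4-iodoresorcinol)
Product: 8 3-hydroxy-4-iodophenyl pivalate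
Conditions: PivCl (1.0 equiv), Et3N (1.05 equiv), CH2Cl2, −40 → 0 °C
Reagents that add atoms: pivaloyl chloride, CC(C)(C)C(Cl)=O
Why: Kinetically controlled mono-acylation with a bulky acyl chloride should take the OH para to iodine, which is unhindered and not engaged with the halogen, so that the OH ortho to iodine stays free for ring D.

Step 5
Reactants: 8 3-hydroxy-4-iodophenyl pivalate; 9 3-chloro-3-methylbut-1-yne
Product: 10 4-iodo-3-[(2-methylbut-3-yn-2-yl)oxy]phenyl pivalate
Conditions: 9 (1.5 equiv), DBU (1.5 equiv), CuCl2·2H2O (1 mol%), MeCN, 0 °C
Reagents that add atoms: none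
Why: Copper-catalysed propargylic etherification of the phenoxide with the tertiary propargylic chloride (via a copper acetylide), run cold so that the aryl iodide and the pivalate should not be touched.

Step 6
Reactants: 10 4-iodo-3-[(2-methylbut-3-yn-2-yl)oxy]phenyl pivalate
Product: 11 8-iodo-2,2-dimethyl-2H-chromen-5-yl pivalate
Conditions: xylenes (0.1 M), 140 °C, N2, dark
Reagents that add atoms: none
Why: Thermal aryl propargyl ether Claisen rearrangement to the only free ortho carbon (the other one carries iodine), followed by enolisation, [1,5]-H shift and oxa-6π electrocyclisation, should close ring D as the 2,2-dimethyl-2H-chromene with iodine at C8.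

Step 7
Reactants: 6 8-formyl-5-methoxy-2H-chromen-7-yl pivalate; 11 8-iodo-2,2-dimethyl-2H-chromen-5-yl pivalate
Product: 12 8-[(3R)-8-formyl-5-methoxy-7-(pivaloyloxy)chroman-3-yl]-2,2-dimethyl-2H-chromen-5-yl pivalate
Conditions: 11 (1.0 equiv), 6 (1.5 equiv), Pd(dba)2 (5 mol%), Xyl-SDP(O) (6 mol%, the enantiomer that gives 3R), HCO2Na (2.0 equiv), DMF, 60 °C, N2
Reagents that add atoms: none
Why: Proposed new method: zerovalent palladium adds oxidatively into the C8–I bond of 11, the C3=C4 bond of 6 inserts syn and face-selectively into the aryl–palladium bond (aryl to C3, palladium to the benzylic C4 as an η3-benzyl species), and, because the only β-hydrogen at C3 is anti to palladium, the alkyl palladium species exchanges with formate, loses CO2 and closes by C–H reductive elimination. The closest known chemistry is the racemic palladium-catalysed hydroarylation and oxyarylation of 2H-chromenes with aryl iodides, which arylates C3 and underlies isoflavan and pterocarpan syntheses, together with enantioselective intermolecular reductive Heck reactions of norbornenes and asymmetric Heck arylations of cyclic alkenes. No ring is closed: the step joins the finished bicycles (rings A and C, rings B and D) at the C3–C1' bond and so completes the skeleton. The new C3 stereocentre is controlled by the chiral ligand on palladium, which differentiates the two enantiotopic faces of the planar chromene in the insertion step, and it is not touched again because C4 becomes a CH2 group. Regioselectivity rests on the styrene-type polarisation of the chromene (benzylic palladium), chemoselectivity over the ring D alkene on the gem-dimethyl group next to it and on the excess of 6, and the endocyclic allylic C2–O bond lies close to the alkene plane and should resist ionisation by zerovalent palladium.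

Step 8
Reactants: 12 8-[(3R)-8-formyl-5-methoxy-7-(pivaloyloxy)chroman-3-yl]-2,2-dimethyl-2H-chromen-5-yl pivalate
Product: 13 (3R)-7-hydroxy-3-(5-hydroxy-2,2-dimethyl-2H-chromen-8-yl)-5-methoxychromane-8-carbaldehyde
Conditions: K2CO3 (3 equiv), MeOH–THF 3:1, 0 → 25 °C, N2; aq. NH4Cl
Reagents that add atoms: none
Why: Base-mediated transesterification of both aryl pivalates with methanol at room temperature should leave the chelated aldehyde, the ring D double bond and the non-acidic C3 stereocentre untouched.

**Compound list**

1 | 2,4,6-trihydroxybenzaldehyde | O=Cc1c(O)cc(O)cc1O | starting material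
2 | 2,6-dihydroxy-4-methoxybenzaldehyde | COc1cc(O)c(C=O)c(O)c1 | intermediate
3 | 3-bromoprop-1-yne (propargyl bromide) | C#CCBr | starting material
4 | 2-hydroxy-4-methoxy-6-(prop-2-yn-1-yloxy)benzaldehyde | COc1cc(O)c(C=O)c(OCC#C)c1 | intermediate
5 | 7-hydroxy-5-methoxy-2H-chromene-8-carbaldehyde | COc1cc(O)c(C=O)c2OCC=Cc12 | intermediate
6 | 8-formyl-5-methoxy-2H-chromen-7-yl pivalate | COc1cc(OC(=O)C(C)(C)C)c(C=O)c2OCC=Cc12 | intermediate
7 | 4-iodobenzene-1,3-diol (4-iodoresorcinol) | Oc1ccc(I)c(O)c1 | starting material
8 | 3-hydroxy-4-iodophenyl pivalate | CC(C)(C)C(=O)Oc1ccc(I)c(O)c1 | intermediate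
9 | 3-chloro-3-methylbut-1-yne | CC(C)(Cl)C#C | starting material
10 | 4-iodo-3-[(2-methylbut-3-yn-2-yl)oxy]phenyl pivalate | CC(C)(C)C(=O)Oc1ccc(I)c(OC(C)(C)C#C)c1 | intermediate
11 | 8-iodo-2,2-dimethyl-2H-chromen-5-yl pivalate | CC(C)(C)C(=O)Oc1ccc(I)c2OC(C)(C)C=Cc12 | intermediate
12 | 8-[(3R)-8-formyl-5-methoxy-7-(pivaloyloxy)chroman-3-yl]-2,2-dimethyl-2H-chromen-5-yl pivalate | COc1cc(OC(=O)C(C)(C)C)c(C=O)c2c1C[C@H](c1ccc(OC(=O)C(C)(C)C)c3c1OC(C)(C)C=C3)CO2 | intermediate
13 | (3R)-7-hydroxy-3-(5-hydroxy-2,2-dimethyl-2H-chromen-8-yl)-5-methoxychromane-8-carbaldehyde | COc1cc(O)c(C=O)c2c1C[C@H](c1ccc(O)c3c1OC(C)(C)C=C3)CO2 | target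

**Step count and risks**

Total step count: 8. Longest linear sequence: 5 steps (steps 1, 2, 3, 7, 8 or steps 4, 5, 6, 7, 8).

Steps most likely to fail:

Step 7 (enantioselective reductive Heck union). The insertion may show poor facial selectivity, or formate may reduce the aryl palladium species before the chromene inserts. The fallback uses known chemistry and sets out from 6 and 11. The same hydroarylation would be run with an achiral catalyst (Pd(OAc)2, PPh3, HCO2Na, Bu4NCl, DMF, 60 °C), a known reaction type for 2H-chromenes and aryl iodides, to give racemic 8-[8-formyl-5-methoxy-7-(pivaloyloxy)chroman-3-yl]-2,2-dimethyl-2H-chromen-5-yl pivalate F1. Preparative chromatography on a chiral stationary phase (supercritical CO2/MeOH, amylose tris(3,5-dimethylphenylcarbamate)) would separate F1 into 12 and its (3S)-enantiomer, 8-[(3S)-8-formyl-5-methoxy-7-(pivaloyloxy)chroman-3-yl]-2,2-dimethyl-2H-chromen-5-yl pivalate F2, which is set aside. The route is rejoined at 12.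

Step 5 (propargylic etherification next to iodine). Copper may couple the terminal alkyne at the aryl iodide, or HCl may be eliminated from 9 faster than the hindered phenoxide is alkylated. The fallback sets out from 8 and builds ring D without any propargyl ether: condensation with 3-methylbut-2-enal in the presence of PhB(OH)2 and propionic acid (toluene, reflux, water separator). The aryl borate should deliver the aldehyde to the only free ortho carbon and give 8-iodo-4-(2-methylprop-1-en-1-yl)-2-phenyl-4H-1,3,2-benzodioxaborin-5-yl pivalate F3, which is not isolated. On further heating F3 should lose phenylboronic acid to an ortho-quinone methide that closes by oxa-6π electrocyclisation. The route is rejoined at 11; steps 5 and 6 are bypassed.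

Step 1 (mono-methylation). Over-methylation or C-methylation of the phloroglucinol-type phenoxide may erode the yield of 2. The fallback sets out from 1 and takes selectivity from chelation instead of kinetics: exhaustive O-methylation (excess Me2SO4, K2CO3, acetone, reflux) to 2,4,6-trimethoxybenzaldehyde F4, then cleavage of the two methoxy groups ortho to the formyl group with AlCl3 (excess, CH2Cl2, 0 → 40 °C; aq. HCl). The para methoxy group is not chelation-activated and should remain. The route is rejoined at 2.

**Further compounds**

F1 | step 7 | racemic 8-[8-formyl-5-methoxy-7-(pivaloyloxy)chroman-3-yl]-2,2-dimethyl-2H-chromen-5-yl pivalate | COc1cc(OC(=O)C(C)(C)C)c(C=O)c2c1CC(c1ccc(OC(=O)C(C)(C)C)c3c1OC(C)(C)C=C3)CO2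
F2 | step 7 | 8-[(3S)-8-formyl-5-methoxy-7-(pivaloyloxy)chroman-3-yl]-2,2-dimethyl-2H-chromen-5-yl pivalate | COc1cc(OC(=O)C(C)(C)C)c(C=O)c2c1C[C@@H](c1ccc(OC(=O)C(C)(C)C)c3c1OC(C)(C)C=C3)CO2
F3 | step 5 | 8-iodo-4-(2-methylprop-1-en-1-yl)-2-phenyl-4H-1,3,2-benzodioxaborin-5-yl pivalate | CC(C)=CC1OB(c2ccccc2)Oc2c(I)ccc(OC(=O)C(C)(C)C)c12
F4 | step 1 | 2,4,6-trimethoxybenzaldehyde | COc1cc(OC)c(C=O)c(OC)c1
A1 | direct plan | 3-[(2-methylbut-3-yn-2-yl)oxy]-4-(oxetan-3-yl)phenyl pivalate | CC(C)(C)C(=O)Oc1ccc(C2COC2)c(OC(C)(C)C#C)c1
A2 | direct plan | 2,6-dihydroxy-4-methoxybenzaldehyde | COc1cc(O)c(C=O)c(O)c1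
A3 | direct plan | 4-[(2R)-1-(3-formyl-2,4-dihydroxy-6-methoxyphenyl)-3-hydroxypropan-2-yl]-3-[(2-methylbut-3-yn-2-yl)oxy]phenyl pivalate | COc1cc(O)c(C=O)c(O)c1C[C@H](c1ccc(OC(=O)C(C)(C)C)cc1OC(C)(C)C#C)CO
A4 | direct plan | 4-[(3R)-8-formyl-7-hydroxy-5-methoxychroman-3-yl]-3-[(2-methylbut-3-yn-2-yl)oxy]phenyl pivalate | COc1cc(O)c(C=O)c2c1C[C@H](c1ccc(OC(=O)C(C)(C)C)cc1OC(C)(C)C#C)CO2
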